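## Retrosynthetic overview

- Locants: dioxane O1, O2, C3 (CH2CO2Me), C4 (Et), C5 (CH2), C6 (quaternary), chain C7–C14. The end game is esterification, preceded by Julia–Kocienski olefination (C11=C12, sulfone 25 + propanal), diimide saturation of two alkynes and cobalt removal.
- Key disconnection: C4–C5 and O1–C6 are formed in one operation, a Lewis-acid formal [4+2] annulation of the cobalt-complexed peroxy lactone 20 (C4, C3, O2, O1) with enyne 11 (C5=C6 plus the whole side chain).
- Enabling feature: C5 is a CH2 between C4 and the fully substituted, oxygen-bearing C6. A 1,1-disubstituted alkene C5=C6 adding to a C4 cation therefore puts the new tertiary cation on exactly the carbon that O1, the far end of the C4–C3–O2–O1 array, reaches in a six-membered closure.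
- Temporary devices, all removed later: a γ-lactone that ties the acetic acid arm to C4 as the leaving group; a Co2(CO)6-ethynyl group as the C4 ethyl precursor; the C7≡C8 alkyne as a slim, cation-stabilising chain; tert-butyl on O1.
- Ring order: the temporary γ-lactone (steps 9–10) is opened in step 12, where the 1,2-dioxane, the only ring of the target, closes. C10 comes from an Evans alkylation, C3 from an asymmetric peroxidation, C4 and C6 from step 12.

Key step: step 12

Assumption: the quinine-derived 9-amino-9-deoxy-epi-cinchona amine salt is taken to deliver the hydroperoxide to the enal face that gives the 3S peroxide; if the sense is opposite, its quinidine-derived pseudoenantiomer is used.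

## Route

Step 1
Reactants: 1 (4S)-4-benzyl-1,3-oxazolidin-2-one; 2 butanoyl chloride
Product: 3 (4S)-4-benzyl-3-butanoyl-1,3-oxazolidin-2-one
Conditions: n-BuLi, THF, −78 °C; then 2, −78 → 0 °C
Reagents that add atoms: none
Why: N-acylation of the lithiated Evans oxazolidinone with the acid chloride; no stereocentre is touched.

Step 2
Reactants: 3 (4S)-4-benzyl-3-butanoyl-1,3-oxazolidin-2-one; 4 3-bromoprop-1-yne
Product: 5 (4S)-4-benzyl-3-[(2R)-2-ethylpent-4-ynoyl]-1,3-oxazolidin-2-one
Conditions: NaHMDS, THF, −78 °C; then 4, −78 → −40 °C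
Reagents that add atoms: none
Why: Evans asymmetric alkylation: the chelated Z-sodium enolate is propargylated on the face opposite the benzyl group, which sets the future C10 centre as 2R.

Step 3
Reactants: 5 (4S)-4-benzyl-3-[(2R)-2-ethylpent-4-ynoyl]-1,3-oxazolidin-2-one
Product: 6 (2R)-2-ethylpent-4-yn-1-ol
Conditions: LiBH4, MeOH (1 equiv), Et2O, 0 °C
Reagents that add atoms: none
Why: Reductive cleavage of the N-acyl oxazolidinone with LiBH4 should give the primary alcohol without epimerisation and return the auxiliary; the terminal alkyne is inert.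

Step 4
Reactants: 6 (2R)-2-ethylpent-4-yn-1-ol; 7 1-phenyl-1H-tetrazole-5-thiol
Product: 8 5-{[(2R)-2-ethylpent-4-yn-1-yl]sulfanyl}-1-phenyl-1H-tetrazole
Conditions: PPh3, DIAD, THF, 0 °C → rt
Reagents that add atoms: none
Why: Mitsunobu thioetherification of the primary alcohol with the acidic tetrazole thiol (first half of a Julia–Kocienski sulfone preparation); the stereocentre is not involved.

Step 5
Reactants: 8 5-{[(2R)-2-ethylpent-4-yn-1-yl]sulfanyl}-1-phenyl-1H-tetrazole
Product: 9 5-{[(2R)-2-ethylpent-4-yn-1-yl]sulfonyl}-1-phenyl-1H-tetrazole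
Conditions: (NH4)6Mo7O24·4H2O (10 mol %), 30 % aq. H2O2, EtOH, 0 °C → rt
Reagents that add atoms: hydrogen peroxide, OO
Why: Molybdate-catalysed H2O2 oxidation of the sulfide to the sulfone; it is done before the enyne is built so that no electron-rich alkene is exposed, and the terminal alkyne is not oxidised.

Step 6
Reactants: 9 5-{[(2R)-2-ethylpent-4-yn-1-yl]sulfonyl}-1-phenyl-1H-tetrazole; 10 2-bromobut-1-ene
Product: 11 5-{[(2R)-2-ethyl-6-methylideneoct-4-yn-1-yl]sulfonyl}-1-phenyl-1H-tetrazole
Conditions: PdCl2(PPh3)2 (3 mol %), CuI (6 mol %), Et3N, THF, rt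
Reagents that add atoms: none
Why: Sonogashira coupling of the terminal alkyne with the vinyl bromide gives the 2-ethyl-1,3-enyne; Et3N is too weak a base to touch the sulfone α-CH2.

Step 7
Reactants: 12 (2E)-4,4-dimethoxybut-2-enal; 13 ethynylmagnesium bromide
Product: 14 (4E)-6,6-dimethoxyhex-4-en-1-yn-3-ol (racemic)
Conditions: THF, −78 → 0 °C; aqueous work-up
Reagents that add atoms: none
Why: 1,2-Addition of the alkynyl Grignard reagent to the enal carbonyl with the acetal untouched; the new carbinol centre is left racemic on purpose because it is ionised in step 12.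

Step 8
Reactants: 14 (4E)-6,6-dimethoxyhex-4-en-1-yn-3-ol
Product: 15 (2E)-4-hydroxyhex-2-en-5-ynal (racemic)
Conditions: Amberlyst-15 (cat.), acetone/H2O 20:1, 0 °C → rt; used directly
Reagents that add atoms: water, O
Why: Mild acid hydrolysis of the dimethyl acetal releases the (E)-enal; the E geometry prevents lactol formation, so the γ-hydroxy enal stays available for iminium catalysis.

Step 9
Reactants: 15 (2E)-4-hydroxyhex-2-en-5-ynal; 16 tert-butyl hydroperoxide
Product: 18 (4S)-4-(tert-butylperoxy)-5-ethynyloxolan-2-ol (C2/C5 epimer mixture), via open-chain aldehyde 17 (not isolated)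
Conditions: 9-amino-9-deoxy-epi-quinine (10 mol %), TFA (20 mol %), toluene, 0 °C
Reagents that add atoms: none
Why: Amine-catalysed enantioselective conjugate addition of an alkyl hydroperoxide to an enal (iminium activation, a known reaction type): the catalyst shields one face of the iminium ion and sets C3 as S, and the γ-hydroxyl traps the β-peroxy aldehyde 17 as lactol 18, which should protect it from retro-addition and epoxide formation.

Step 10
Reactants: 18 (4S)-4-(tert-butylperoxy)-5-ethynyloxolan-2-ol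
Product: 19 (4S)-4-(tert-butylperoxy)-5-ethynyloxolan-2-one (C5 epimer mixture)
Conditions: TEMPO (10 mol %), PhI(OAc)2, CH2Cl2, rt
Reagents that add atoms: none
Why: TEMPO/PhI(OAc)2 oxidation of the lactol to the γ-lactone under neutral conditions that leave the peroxide, the alkyne and the C4 stereocentre untouched.

Step 11
Reactants: 19 (4S)-4-(tert-butylperoxy)-5-ethynyloxolan-2-one
Product: 20 hexacarbonyldicobalt complex of 19 at the alkyne
Conditions: Co2(CO)8 (1.05 equiv), CH2Cl2, rt
Reagents that add atoms: dicobalt octacarbonyl, O=C=[Co](=C=O)(=C=O)(=C=O)[Co](=C=O)(=C=O)(=C=O)=C=O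
Why: Complexation of the terminal alkyne with Co2(CO)8 gives the alkyne–Co2(CO)6 complex needed for a Nicholas reaction; no other group reacts.

Step 12
Reactants: 20 hexacarbonyldicobalt complex of (4S)-4-(tert-butylperoxy)-5-ethynyloxolan-2-one; 11 5-{[(2R)-2-ethyl-6-methylideneoct-4-yn-1-yl]sulfonyl}-1-phenyl-1H-tetrazole
Product: 23 hexacarbonyldicobalt complex (at the 4-ethynyl group) of 2-[(3S,4R,6R)-6-ethyl-4-ethynyl-6-{(4R)-4-ethyl-5-[(1-phenyl-1H-tetrazol-5-yl)sulfonyl]pent-1-yn-1-yl}-1,2-dioxan-3-yl]acetic acid, via Nicholas cation 21 (not isolated), via tertiary propargylic cation 22 (not isolated)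
Conditions: 11 (1.3 equiv), BF3·OEt2 (3 equiv), CH2Cl2, −78 → −20 °C; pH 4 buffer
Reagents that add atoms: none
Why: Proposed new method: BF3 ionises the propargylic lactone C–O bond of 20 to the Co2(CO)6-stabilised (Nicholas) cation 21, whose carboxylate is parked as its BF3 adduct; the CH2 terminus (C5) of enyne 11 adds to C4 to give the tertiary propargylic cation 22 at C6, and the tert-butyl-bearing peroxide oxygen attacks C6 and loses isobutene, which closes the 1,2-dioxane irreversibly whereas return of the carboxylate (lactone or seven-membered ring) is reversible. The closest known reaction types are the Nicholas reaction with alkene π-nucleophiles, the Lewis-acid [3+2] annulation of silyl peroxycarbenium ions with alkenes, and the dealkylative cyclisation of tert-butyl peroxides onto cationic carbon. The 1,2-dioxane closes by O1–C6 bond formation at a planar tertiary cation through a six-membered chair transition state. C4 is set in the C–C bond formation by Felkin–Anh-type attack anti to the C3–O bond with the small C3–H turned towards the bulky cobalt cluster (3,4-cis), and C6 is set in the ring closure, where the cobalt-bearing C4 substituent is equatorial, the rod-like C7≡C8 alkynyl group (A value about 0.4 kcal/mol) takes the axial site and ethyl (about 1.8 kcal/mol) the equatorial one; C3 is untouched and both epimers at the propargylic carbon of 20 converge on 21. The step needs attack at the propargylic carbon only (secured by cobalt complexation), attack by the CH2 end of the enyne (gives the tertiary propargylic cation), and capture by peroxide oxygen before proton loss (secured by the 1,4-relationship of O1 and C4 and the low temperature).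

Step 13
Reactants: 23 hexacarbonyldicobalt complex of the diyne acid
Product: 24 2-[(3S,4R,6R)-6-ethyl-4-ethynyl-6-{(4R)-4-ethyl-5-[(1-phenyl-1H-tetrazol-5-yl)sulfonyl]pent-1-yn-1-yl}-1,2-dioxan-3-yl]acetic acid
Conditions: (NH4)2Ce(NO3)6, acetone, −10 °C
Reagents that add atoms: none
Why: Oxidative decomplexation of the alkyne–Co2(CO)6 unit with CAN, the standard release after a Nicholas reaction; dialkyl peroxide, sulfone and acid are stable to Ce(IV).

Step 14
Reactants: 24 2-[(3S,4R,6R)-6-ethyl-4-ethynyl-6-{(4R)-4-ethyl-5-[(1-phenyl-1H-tetrazol-5-yl)sulfonyl]pent-1-yn-1-yl}-1,2-dioxan-3-yl]acetic acid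
Product: 25 2-[(3S,4S,6S)-4,6-diethyl-6-{(4R)-4-ethyl-5-[(1-phenyl-1H-tetrazol-5-yl)sulfonyl]pentyl}-1,2-dioxan-3-yl]acetic acid
Conditions: 2-nitrobenzenesulfonohydrazide (excess, in portions), Et3N, CH2Cl2, rt
Reagents that add atoms: none
Why: Diimide generated from the sulfonohydrazide saturates both alkynes by concerted syn H2 transfer without cleaving the O–O bond, turning the ethynyl group into the C4 ethyl group and C7≡C8 into the chain; no stereocentre changes (the descriptors at C4 and C6 change only by CIP priority).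

Step 15
Reactants: 25 2-[(3S,4S,6S)-4,6-diethyl-6-{(4R)-4-ethyl-5-[(1-phenyl-1H-tetrazol-5-yl)sulfonyl]pentyl}-1,2-dioxan-3-yl]acetic acid; 26 propanal
Product: 27 2-[(3S,4S,6S)-4,6-diethyl-6-[(4R,5E)-4-ethyloct-5-en-1-yl]-1,2-dioxan-3-yl]acetic acid
Conditions: KHMDS (2.2 equiv), DME, −60 °C; then 26, −60 °C → rt; aq. NH4Cl
Reagents that add atoms: none
Why: Julia–Kocienski olefination: the tetrazolyl sulfonyl carbanion adds to propanal and Smiles rearrangement with loss of SO2 gives the E-alkene (the usual E preference of phenyltetrazolyl sulfones with KHMDS in DME), while the carboxylate formed by the first equivalent of base protects the β-peroxy acid from enolisation.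

Step 16
Reactants: 27 2-[(3S,4S,6S)-4,6-diethyl-6-[(4R,5E)-4-ethyloct-5-en-1-yl]-1,2-dioxan-3-yl]acetic acid
Product: 28 methyl 2-[(3S,4S,6S)-4,6-diethyl-6-[(4R,5E)-4-ethyloct-5-en-1-yl]-1,2-dioxan-3-yl]acetate (target)
Conditions: TMSCHN2, toluene/MeOH 4:1, 0 °C
Reagents that add atoms: (trimethylsilyl)diazomethane, C[Si](C)(C)C=[N+]=[N-]
Why: Methylation of the carboxylic acid with TMSCHN2/MeOH under neutral conditions that the base-sensitive β-peroxy ester tolerates should give the target.

## Compound list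

1 | (4S)-4-benzyl-1,3-oxazolidin-2-one | O=C1N[C@@H](Cc2ccccc2)CO1 | starting material
2 | butanoyl chloride | CCCC(=O)Cl | starting material
3 | (4S)-4-benzyl-3-butanoyl-1,3-oxazolidin-2-one | CCCC(=O)N1[C@@H](Cc2ccccc2)COC1=O | intermediate
4 | 3-bromoprop-1-yne | C#CCBr | starting material
5 | (4S)-4-benzyl-3-[(2R)-2-ethylpent-4-ynoyl]-1,3-oxazolidin-2-one | C#CC[C@@H](CC)C(=O)N1[C@@H](Cc2ccccc2)COC1=O | intermediate
6 | (2R)-2-ethylpent-4-yn-1-ol | C#CC[C@@H](CC)CO | intermediate
7 | 1-phenyl-1H-tetrazole-5-thiol | Sc1nnnn1-c1ccccc1 | starting material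
8 | 5-{[(2R)-2-ethylpent-4-yn-1-yl]sulfanyl}-1-phenyl-1H-tetrazole | C#CC[C@@H](CC)CSc1nnnn1-c1ccccc1 | intermediate
9 | 5-{[(2R)-2-ethylpent-4-yn-1-yl]sulfonyl}-1-phenyl-1H-tetrazole | C#CC[C@@H](CC)CS(=O)(=O)c1nnnn1-c1ccccc1 | intermediate
10 | 2-bromobut-1-ene | C=C(Br)CC | starting material
11 | 5-{[(2R)-2-ethyl-6-methylideneoct-4-yn-1-yl]sulfonyl}-1-phenyl-1H-tetrazole | C=C(CC)C#CC[C@@H](CC)CS(=O)(=O)c1nnnn1-c1ccccc1 | intermediate
12 | (2E)-4,4-dimethoxybut-2-enal | COC(OC)/C=C/C=O | starting material
13 | ethynylmagnesium bromide | C#C[Mg]Br | starting material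
14 | (4E)-6,6-dimethoxyhex-4-en-1-yn-3-ol (racemic) | C#CC(O)/C=C/C(OC)OC | intermediate
15 | (2E)-4-hydroxyhex-2-en-5-ynal (racemic) | C#CC(O)/C=C/C=O | intermediate
16 | tert-butyl hydroperoxide | CC(C)(C)OO | starting material
17 | (3S)-3-(tert-butylperoxy)-4-hydroxyhex-5-ynal (C4 epimers; not isolated) | O=CC[C@H](OOC(C)(C)C)C(O)C#C | intermediate
18 | (4S)-4-(tert-butylperoxy)-5-ethynyloxolan-2-ol (C2/C5 epimers) | C#CC1OC(O)C[C@@H]1OOC(C)(C)C | intermediate
19 | (4S)-4-(tert-butylperoxy)-5-ethynyloxolan-2-one (C5 epimers) | C#CC1OC(=O)C[C@@H]1OOC(C)(C)C | intermediate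
20 | hexacarbonyldicobalt complex of 19 at the alkyne | [CH]12[C]3(C4OC(=O)C[C@@H]4OOC(C)(C)C)[Co]1(=C=O)(=C=O)(=C=O)[Co]23(=C=O)(=C=O)=C=O | intermediate
21 | Nicholas cation: Co2(CO)6-stabilised propargylic cation with BF3-bound carboxylate (not isolated) | F[B-](F)(F)OC(=O)C[C@H](OOC(C)(C)C)[CH+][C]12[CH]3[Co]1(=C=O)(=C=O)(=C=O)[Co]23(=C=O)(=C=O)=C=O | intermediate
22 | tertiary propargylic cation after C4–C5 bond formation (not isolated) | F[B-](F)(F)OC(=O)C[C@H](OOC(C)(C)C)[C@H](C[C+](CC)C#CC[C@@H](CC)CS(=O)(=O)c4nnnn4-c5ccccc5)[C]12[CH]3[Co]1(=C=O)(=C=O)(=C=O)[Co]23(=C=O)(=C=O)=C=O | intermediate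
23 | hexacarbonyldicobalt complex (at the 4-ethynyl group) of 24 | c2ccccc2-n3nnnc3S(=O)(=O)C[C@H](CC)CC#C[C@@]1(CC)C[C@H]([C]45[CH]6[Co]4(=C=O)(=C=O)(=C=O)[Co]56(=C=O)(=C=O)=C=O)[C@H](CC(=O)O)OO1 | intermediate
24 | 2-[(3S,4R,6R)-6-ethyl-4-ethynyl-6-{(4R)-4-ethyl-5-[(1-phenyl-1H-tetrazol-5-yl)sulfonyl]pent-1-yn-1-yl}-1,2-dioxan-3-yl]acetic acid | c2ccccc2-n3nnnc3S(=O)(=O)C[C@H](CC)CC#C[C@@]1(CC)C[C@H](C#C)[C@H](CC(=O)O)OO1 | intermediate
25 | 2-[(3S,4S,6S)-4,6-diethyl-6-{(4R)-4-ethyl-5-[(1-phenyl-1H-tetrazol-5-yl)sulfonyl]pentyl}-1,2-dioxan-3-yl]acetic acid | c2ccccc2-n3nnnc3S(=O)(=O)C[C@H](CC)CCC[C@@]1(CC)C[C@H](CC)[C@H](CC(=O)O)OO1 | intermediate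
26 | propanal | CCC=O | starting material
27 | 2-[(3S,4S,6S)-4,6-diethyl-6-[(4R,5E)-4-ethyloct-5-en-1-yl]-1,2-dioxan-3-yl]acetic acid | CC/C=C/[C@H](CC)CCC[C@@]1(CC)C[C@H](CC)[C@H](CC(=O)O)OO1 | intermediate
28 | methyl 2-[(3S,4S,6S)-4,6-diethyl-6-[(4R,5E)-4-ethyloct-5-en-1-yl]-1,2-dioxan-3-yl]acetate | CC/C=C/[C@H](CC)CCC[C@@]1(CC)C[C@H](CC)[C@H](CC(=O)OC)OO1 | target

## Step count and risks

Total step count: 16. Longest linear sequence: 11 steps (steps 1–6 and 12–16).

**Step 12 (proposed new method).** The tertiary cation may lose a proton to give an open-chain diene-yne, the carboxylate may compete for the cation, facial selectivity at C4 or C6 may be poor, or the cobalt cluster and BF3 may degrade the peroxide. The fallback sets out from 20 and 11, makes the two bonds in two known operations, and comes back at 23. Lewis-acid Nicholas alkylation of alkene 11 by 20 with chloride capture (TiCl4, CH2Cl2, −78 °C) gives the hexacarbonyldicobalt complex of (3S,4R,10R)-3-(tert-butylperoxy)-6-chloro-6,10-diethyl-4-ethynyl-11-[(1-phenyl-1H-tetrazol-5-yl)sulfonyl]undec-7-ynoic acid F1 (C6 epimers). Silver-assisted ionisation of this tertiary propargylic chloride (AgBF4, CH2Cl2, −40 °C) then closes the ring by dealkylative attack of the tert-butyl peroxide, the known silver-mediated cyclisation of halo peroxides, and gives 23.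

**Step 9.** The enamine formed after peroxide addition may attack the O–O bond and give the epoxide, the racemic γ-carbinol centre may erode the catalyst's facial control, or the enal may divert into dienamine chemistry. The fallback is a chiral-pool route that sets out from tert-butyl hydroperoxide 16 and commercial dimethyl (R)-malate, uses 13, and comes back at lactone 19.
- Triflation (Tf2O, 2,6-lutidine, CH2Cl2, −78 °C) gives dimethyl (2R)-2-{[(trifluoromethyl)sulfonyl]oxy}butanedioate F2.
- SN2 displacement with 16 and K2CO3, with inversion, gives dimethyl (2S)-2-(tert-butylperoxy)butanedioate F3.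
- DIBAL-H (1 equiv, −78 °C) reduces the more electrophilic α-peroxy ester to methyl (3S)-3-(tert-butylperoxy)-4-oxobutanoate F4.
- Addition of 13 at −78 °C gives methyl (3S)-3-(tert-butylperoxy)-4-hydroxyhex-5-ynoate F5, which lactonises with catalytic TsOH to 19.

**Step 14.** Saturation of the hindered internal alkyne next to the quaternary C6 may stall, and long exposure to a large excess of reagent may start to cleave the peroxide. The fallback sets out from 24 and comes back at 25 through an isolable diene. Lindlar semi-hydrogenation (H2, Pd/CaCO3–Pb, quinoline, EtOAc) gives 2-[(3S,4R,6R)-4-ethenyl-6-ethyl-6-{(1Z,4R)-4-ethyl-5-[(1-phenyl-1H-tetrazol-5-yl)sulfonyl]pent-1-en-1-yl}-1,2-dioxan-3-yl]acetic acid F6. Its two alkenes are then saturated with a small excess of diimide or with H2 and RhCl(PPh3)3 to give 25.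

## Further compounds

F1 | step 12 | hexacarbonyldicobalt complex of (3S,4R,10R)-3-(tert-butylperoxy)-6-chloro-6,10-diethyl-4-ethynyl-11-[(1-phenyl-1H-tetrazol-5-yl)sulfonyl]undec-7-ynoic acid (C6 epimers) | OC(=O)C[C@H](OOC(C)(C)C)[C@H](CC(Cl)(CC)C#CC[C@@H](CC)CS(=O)(=O)c4nnnn4-c5ccccc5)[C]12[CH]3[Co]1(=C=O)(=C=O)(=C=O)[Co]23(=C=O)(=C=O)=C=O
F2 | step 9 | dimethyl (2R)-2-{[(trifluoromethyl)sulfonyl]oxy}butanedioate | COC(=O)C[C@@H](OS(=O)(=O)C(F)(F)F)C(=O)OC
F3 | step 9 | dimethyl (2S)-2-(tert-butylperoxy)butanedioate | COC(=O)C[C@H](OOC(C)(C)C)C(=O)OC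
F4 | step 9 | methyl (3S)-3-(tert-butylperoxy)-4-oxobutanoate | COC(=O)C[C@H](OOC(C)(C)C)C=O
F5 | step 9 | methyl (3S)-3-(tert-butylperoxy)-4-hydroxyhex-5-ynoate (C4 epimers) | COC(=O)C[C@H](OOC(C)(C)C)C(O)C#C
F6 | step 14 | 2-[(3S,4R,6R)-4-ethenyl-6-ethyl-6-{(1Z,4R)-4-ethyl-5-[(1-phenyl-1H-tetrazol-5-yl)sulfonyl]pent-1-en-1-yl}-1,2-dioxan-3-yl]acetic acid | c2ccccc2-n3nnnc3S(=O)(=O)C[C@H](CC)C/C=C\[C@@]1(CC)C[C@H](C=C)[C@H](CC(=O)O)OO1
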